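**Plan**

1. Retrosynthesis: both interflavan C4–C8 bonds are cut, the upper one first. In the middle unit the C2–C3 bond of ring C is cut as well, which leads back to a C2–C4 bond, that is, to a trans-2-aryl-2,3-dihydrobenzofuran whose exocyclic acetal carbon is the later C3. This five-membered ring comes from a flavanone by a shift of C4a from C4 to C3.
2. Forward: the lower unit is benzylated (−)-epiafzelechin. Ring C of the middle unit grows from five to six atoms in the same operation that joins its C4 to C8 of the lower unit. The upper unit (a 4-alkoxy-epiafzelechin) is attached last, and hydrogenolysis ends the route.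
3. Feature used: ring A of the middle unit carries O1, O5 and O7 ortho/para to C4, so a cation at C4 is far more stable than an alkoxycarbenium ion on the neighbouring exocyclic carbon. C2, which bears O1 and ring B, can therefore migrate to that carbon.
4. Stereochemistry: upper and lower units come from (−)-epiafzelechin (C4 of the upper unit is set trans to its 3-OH). C2 of the middle unit (ent series) comes from a rhodium-catalysed asymmetric 1,4-addition and is carried through the ring contraction. C3 and C4 of the middle unit arise in the key step under control of C2.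

Key step: step 8

Remark: (−)-epiafzelechin (2R,3R) is taken as a purchasable natural flavan-3-ol, and 5,7-dihydroxychromone as a purchasable chromone.
Remark: the bisphosphine antipode in step 4 is the one that delivers the 2R flavanone; it is written as (R) and is exchanged for (S) if the sense of induction proves opposite.

**Route**

Step 1
Reactants: 1 (−)-epiafzelechin
Product: 2 5,7,4'-tri-O-benzyl-(−)-epiafzelechin
Conditions: BnBr (3.3 equiv), K2CO3 (4 equiv), DMF, 0 °C to rt, argon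
Reagents that add atoms: benzyl bromide, BrCc1ccccc1
Why: Williamson etherification in which only the three phenols are deprotonated by K2CO3, so the secondary 3-OH stays free and no stereocentre is touched.

Step 2
Reactants: 2 5,7,4'-tri-O-benzyl-(−)-epiafzelechin
Product: 3 (2R,3R,4S)-5,7-bis(benzyloxy)-2-[4-(benzyloxy)phenyl]-4-(2-ethoxyethoxy)chroman-3-ol (4β ether)
Conditions: DDQ (2 equiv), 2-ethoxyethanol (6 equiv), CH2Cl2, rt
Reagents that add atoms: 2-ethoxyethanol, CCOCCO
Why: DDQ abstracts hydride from C4, which is benzylic to the electron-rich ring A, and the alcohol adds to the cation trans to the 3-OH (known oxidative C4 etherification of benzylated flavan-3-ols), which should give the 4β ether.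

Step 3
Reactants: 4 5,7-dihydroxy-4H-chromen-4-one
Product: 5 5,7-bis(benzyloxy)-4H-chromen-4-one
Conditions: BnBr (2.6 equiv), K2CO3 (3 equiv), DMF, 70 °C
Reagents that add atoms: benzyl bromide, BrCc1ccccc1
Why: Williamson etherification of both phenols, the hydrogen-bonded 5-OH needing heat, while the chromone ring is inert to carbonate.

Step 4
Reactants: 5 5,7-bis(benzyloxy)-4H-chromen-4-one; 6 [4-(benzyloxy)phenyl]boronic acid
Product: 7 (2R)-5,7-bis(benzyloxy)-2-[4-(benzyloxy)phenyl]chroman-4-one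
Conditions: 6 (3 equiv), [Rh(OH)(cod)]2 (2.5 mol %; cod = 1,5-cyclooctadiene), (R)-MeO-F12-BIPHEP [6,6'-dimethoxy-2,2'-bis{bis(3,4,5-trifluorophenyl)phosphino}biphenyl] (5.5 mol %), toluene/H2O, 30 °C
Reagents that add atoms: none
Why: Hayashi–Miyaura asymmetric 1,4-addition of the aryl–rhodium species to the chromone enone, in which the electron-poor chiral bisphosphine selects the enone face and so sets C2 (aryl group β, the antipode of the natural flavanone series).

Step 5
Reactants: 7 (2R)-5,7-bis(benzyloxy)-2-[4-(benzyloxy)phenyl]chroman-4-one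
Product: 9 methyl (2R,3R)-4,6-bis(benzyloxy)-2-[4-(benzyloxy)phenyl]-2,3-dihydro-1-benzofuran-3-carboxylate (2,3-trans), via 4-methoxy-2H-chromene enol ether 8 (not isolated)
Conditions: PhI(OAc)2 (1.2 equiv), HC(OMe)3 (solvent), conc. H2SO4 (0.3 equiv), rt; aqueous NaHCO3 work-up
Reagents that add atoms: trimethyl orthoformate, COC(OC)OC; water, O
Why: Hypervalent-iodine oxidative ring contraction of a flavanone, a known route to trans-2-aryl-2,3-dihydrobenzofuran-3-carboxylates, in which the iodane adds to C3 of enol ether 8 anti to the aryl group and C4a shifts from C4 to C3 with loss of PhI; C2 is untouched and the new centre ends trans to the aryl group, which is also the thermodynamic arrangement.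

Step 6
Reactants: 9 methyl (2R,3R)-4,6-bis(benzyloxy)-2-[4-(benzyloxy)phenyl]-2,3-dihydro-1-benzofuran-3-carboxylate
Product: 10 (2R,3R)-4,6-bis(benzyloxy)-2-[4-(benzyloxy)phenyl]-2,3-dihydro-1-benzofuran-3-carbaldehyde (2,3-trans)
Conditions: i-Bu2AlH (1.1 equiv), CH2Cl2, −78 °C; then MeOH and aqueous potassium sodium tartrate
Reagents that add atoms: none
Why: Partial reduction of a methyl ester, in which the tetrahedral aluminium hemiacetal is stable at −78 °C and releases the aldehyde on work-up; the trans arrangement is the thermodynamic one, so enolisation would do no harm.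

Step 7
Reactants: 10 (2R,3R)-4,6-bis(benzyloxy)-2-[4-(benzyloxy)phenyl]-2,3-dihydro-1-benzofuran-3-carbaldehyde
Product: 11 (2R,3R)-4,6-bis(benzyloxy)-2-[4-(benzyloxy)phenyl]-3-[bis(benzyloxy)methyl]-2,3-dihydro-1-benzofuran
Conditions: BnOH (6 equiv), pyridinium p-toluenesulfonate (0.1 equiv), 4 Å molecular sieves, CH2Cl2, rt
Reagents that add atoms: benzyl alcohol, OCc1ccccc1
Why: Acid-catalysed acetalisation in an excess of the alcohol, where the oxocarbenium ion is captured by benzyl alcohol faster than it can rearrange; benzyl is chosen so that the later 3-O substituent falls in the final hydrogenolysis.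

Step 8
Reactants: 11 (2R,3R)-4,6-bis(benzyloxy)-2-[4-(benzyloxy)phenyl]-3-[bis(benzyloxy)methyl]-2,3-dihydro-1-benzofuran; 2 5,7,4'-tri-O-benzyl-(−)-epiafzelechin
Product: 14 3,5,7,4'-tetra-O-benzyl-ent-epiafzelechin-(4α→8)-5,7,4'-tri-O-benzyl-epiafzelechin, via O-benzyl oxocarbenium ion 12 (not isolated), via flavan-4-yl cation 13 (not isolated)
Conditions: 2 (4 equiv), Me3SiOTf (0.5 equiv), 4 Å molecular sieves, CH2Cl2 (0.005 M in 11, which is added slowly), −78 to −40 °C; then Et3N
Reagents that add atoms: none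
Why: Proposed new method: Me3SiOTf ionises the dibenzyl acetal to oxocarbenium ion 12, in which C2 (bearing O1 and the 4-benzyloxyphenyl ring, hence a very good migrating group) shifts with retention from C3 of the benzofuran to the cationic exocyclic carbon, so that ring C grows from five to six atoms and the charge moves to C4, where O1, O5 and O7 of ring A stabilise it (cation 13); C8 of 2 then attacks C4 in a Friedel–Crafts alkylation. The closest known reaction types are the Wagner–Meerwein ring expansion of cycloalkylcarbinyl cations (the step is the formal reverse of a semipinacol ring contraction) and, for the second half, the Me3SiOTf-mediated 4→8 coupling of 4-alkoxyflavan-3-ol derivatives with flavan-3-ol nucleophiles. The pyran ring is closed by a suprafacial 1,2-carbon shift (five-to-six ring expansion) and not by a nucleophilic closure, driven by the greater stability of the 5,7-dioxygenated benzylic cation over an alkoxycarbenium ion and by loss of five-ring strain. C2 keeps its configuration; C3 is set by the rotamer of 12 that turns the oxocarbenium oxygen and its benzyl group away from ring A and the peri benzyloxy group, which places the 3-benzyloxy group cis to the ring B aryl group; C4 is set by attack of 2 anti to the pseudo-axial 3-benzyloxy group (3,4-trans), as is the rule for 2,3-cis flavan-4-yl cations. The step needs migration of C2 in preference to the hydrogen on C3 of the benzofuran (which would end in an aromatic benzofuran) and a shift that is faster than direct arylation of 12; the oxygen lone pair and aryl group on the migrating carbon, high dilution and low temperature are relied on for this, and the excess of 2 with its known C8 preference for the regiochemistry.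

Step 9
Reactants: 14 3,5,7,4'-tetra-O-benzyl-ent-epiafzelechin-(4α→8)-5,7,4'-tri-O-benzyl-epiafzelechin; 3 (2R,3R,4S)-5,7-bis(benzyloxy)-2-[4-(benzyloxy)phenyl]-4-(2-ethoxyethoxy)chroman-3-ol
Product: 15 5,7,4'-tri-O-benzyl-epiafzelechin-(4β→8)-3,5,7,4'-tetra-O-benzyl-ent-epiafzelechin-(4α→8)-5,7,4'-tri-O-benzyl-epiafzelechin
Conditions: 14 (3 equiv, excess recovered), 3 (1 equiv), Me3SiOTf (0.2 equiv), CH2Cl2, −78 °C; then Et3N
Reagents that add atoms: none
Why: Lewis-acid 4→8 coupling of a 4-alkoxyflavan-3-ol with an excess of a flavan-3-ol nucleophile (Friedel–Crafts alkylation), in which the cation from 3 is attacked by the free C8 of the ent-epiafzelechin unit of 14 trans to the 3-OH, which sets the new C4 as 4β.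

Step 10
Reactants: 15 5,7,4'-tri-O-benzyl-epiafzelechin-(4β→8)-3,5,7,4'-tetra-O-benzyl-ent-epiafzelechin-(4α→8)-5,7,4'-tri-O-benzyl-epiafzelechin
Product: 16 epiafzelechin-(4β→8)-ent-epiafzelechin-(4α→8)-epiafzelechin (CNP0191553.2)
Conditions: H2 (1 atm), Pd(OH)2/C, THF/MeOH/H2O, rt; filtration, Sephadex LH-20
Reagents that add atoms: none
Why: Hydrogenolysis of the ten benzyl ethers (nine aryl, one alkyl) under neutral conditions that leave the acid-sensitive interflavan bonds and all stereocentres intact.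

**Compound list**

1 | (−)-epiafzelechin, (2R,3R)-2-(4-hydroxyphenyl)chroman-3,5,7-triol | O[C@@H]1Cc2c(O)cc(O)cc2O[C@@H]1c1ccc(O)cc1 | starting material
2 | 5,7,4'-tri-O-benzyl-(−)-epiafzelechin, (2R,3R)-5,7-bis(benzyloxy)-2-[4-(benzyloxy)phenyl]chroman-3-ol | O[C@@H]1Cc2c(OCc3ccccc3)cc(OCc3ccccc3)cc2O[C@@H]1c1ccc(OCc2ccccc2)cc1 | intermediate
3 | (2R,3R,4S)-5,7-bis(benzyloxy)-2-[4-(benzyloxy)phenyl]-4-(2-ethoxyethoxy)chroman-3-ol (4β ether, 3,4-trans) | O[C@@H]1[C@@H](OCCOCC)c2c(OCc3ccccc3)cc(OCc3ccccc3)cc2O[C@@H]1c1ccc(OCc2ccccc2)cc1 | intermediate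
4 | 5,7-dihydroxy-4H-chromen-4-one | O=c1ccoc2cc(O)cc(O)c12 | starting material
5 | 5,7-bis(benzyloxy)-4H-chromen-4-one | O=c1ccoc2cc(OCc3ccccc3)cc(OCc3ccccc3)c12 | intermediate
6 | [4-(benzyloxy)phenyl]boronic acid | OB(O)c1ccc(OCc2ccccc2)cc1 | starting material
7 | (2R)-5,7-bis(benzyloxy)-2-[4-(benzyloxy)phenyl]chroman-4-one | O=C1C[C@H](c2ccc(OCc3ccccc3)cc2)Oc2cc(OCc3ccccc3)cc(OCc3ccccc3)c12 | intermediate
8 | (2R)-5,7-bis(benzyloxy)-2-[4-(benzyloxy)phenyl]-4-methoxy-2H-chromene (not isolated) | COC1=C[C@H](c2ccc(OCc3ccccc3)cc2)Oc2cc(OCc3ccccc3)cc(OCc3ccccc3)c12 | intermediate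
9 | methyl (2R,3R)-4,6-bis(benzyloxy)-2-[4-(benzyloxy)phenyl]-2,3-dihydro-1-benzofuran-3-carboxylate (2,3-trans) | COC(=O)[C@H]1[C@H](c2ccc(OCc3ccccc3)cc2)Oc2cc(OCc3ccccc3)cc(OCc3ccccc3)c12 | intermediate
10 | (2R,3R)-4,6-bis(benzyloxy)-2-[4-(benzyloxy)phenyl]-2,3-dihydro-1-benzofuran-3-carbaldehyde (2,3-trans) | O=C[C@H]1[C@H](c2ccc(OCc3ccccc3)cc2)Oc2cc(OCc3ccccc3)cc(OCc3ccccc3)c12 | intermediate
11 | (2R,3R)-4,6-bis(benzyloxy)-2-[4-(benzyloxy)phenyl]-3-[bis(benzyloxy)methyl]-2,3-dihydro-1-benzofuran (2,3-trans) | c1ccccc1COC(OCc1ccccc1)[C@H]1[C@H](c2ccc(OCc3ccccc3)cc2)Oc2cc(OCc3ccccc3)cc(OCc3ccccc3)c12 | intermediate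
12 | benzyl{[(2R,3R)-4,6-bis(benzyloxy)-2-[4-(benzyloxy)phenyl]-2,3-dihydro-1-benzofuran-3-yl]methylidene}oxonium (not isolated) | c1ccccc1C[O+]=C[C@H]1[C@H](c2ccc(OCc3ccccc3)cc2)Oc2cc(OCc3ccccc3)cc(OCc3ccccc3)c12 | intermediate
13 | (2S,3S)-3,5,7-tris(benzyloxy)-2-[4-(benzyloxy)phenyl]chroman-4-ylium (2,3-cis; not isolated) | c1c(OCc3ccccc3)cc(OCc3ccccc3)c2c1O[C@@H](c1ccc(OCc3ccccc3)cc1)[C@@H](OCc1ccccc1)[CH+]2 | intermediate
14 | 3,5,7,4'-tetra-O-benzyl-ent-epiafzelechin-(4α→8)-5,7,4'-tri-O-benzyl-epiafzelechin | c1c(OCc3ccccc3)cc(OCc3ccccc3)c2c1O[C@@H](c1ccc(OCc3ccccc3)cc1)[C@@H](OCc1ccccc1)[C@@H]2c1c(OCc3ccccc3)cc(OCc3ccccc3)c2c1O[C@H](c1ccc(OCc3ccccc3)cc1)[C@H](O)C2 | intermediate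
15 | 5,7,4'-tri-O-benzyl-epiafzelechin-(4β→8)-3,5,7,4'-tetra-O-benzyl-ent-epiafzelechin-(4α→8)-5,7,4'-tri-O-benzyl-epiafzelechin | c9ccccc9COc1ccc([C@H]2Oc3cc(OCc9ccccc9)cc(OCc9ccccc9)c3[C@H](c3c(OCc9ccccc9)cc(OCc9ccccc9)c4c3O[C@@H](c3ccc(OCc9ccccc9)cc3)[C@@H](OCc3ccccc3)[C@@H]4c3c(OCc9ccccc9)cc(OCc9ccccc9)c4c3O[C@H](c3ccc(OCc9ccccc9)cc3)[C@H](O)C4)[C@H]2O)cc1 | intermediate
16 | epiafzelechin-(4β→8)-ent-epiafzelechin-(4α→8)-epiafzelechin (CNP0191553.2) | Oc1ccc([C@H]2Oc3cc(O)cc(O)c3[C@H](c3c(O)cc(O)c4c3O[C@@H](c3ccc(O)cc3)[C@@H](O)[C@@H]4c3c(O)cc(O)c4c3O[C@H](c3ccc(O)cc3)[C@H](O)C4)[C@H]2O)cc1 | target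

**Totals**

Total step count: 10. Longest linear sequence: 8 steps (steps 3 to 10, from 4).

**Steps most likely to fail**

Step 8 (key step). What may go wrong: a 1,2-hydride shift in 12 in place of the carbon shift, followed by loss of a proton and aromatisation to a benzofuran; arylation of 12 by 2 before the shift; or reaction through the other rotamer, which would give the 2,3-trans unit. The fallback uses known chemistry without ring expansion and sets out from flavanone 7.
- NaBH4 in MeOH/THF should give (2R,4R)-5,7-bis(benzyloxy)-2-[4-(benzyloxy)phenyl]chroman-4-ol F1.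
- Dehydration (TsOH, toluene, 60 °C) should give (2R)-5,7-bis(benzyloxy)-2-[4-(benzyloxy)phenyl]-2H-chromene F2.
- Hydroboration–oxidation (BH3·THF, then NaOH/H2O2) anti to the aryl group should give 5,7,4'-tri-O-benzyl-ent-afzelechin F3 (2,3-trans).
- Dess–Martin periodinane should give (2S)-5,7-bis(benzyloxy)-2-[4-(benzyloxy)phenyl]chroman-3-one F4.
- Li(s-Bu)3BH at −78 °C should give 5,7,4'-tri-O-benzyl-ent-epiafzelechin F5 (2,3-cis).
- NaH/BnBr should give 3,5,7,4'-tetra-O-benzyl-ent-epiafzelechin F6.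
- DDQ/2-ethoxyethanol should give (2S,3S,4R)-3,5,7-tris(benzyloxy)-2-[4-(benzyloxy)phenyl]-4-(2-ethoxyethoxy)chromane F7.
- Me3SiOTf-mediated coupling of F7 with 2 (4 equiv) at −78 °C comes back to the route at 14.

Step 5. What may go wrong: loss of configuration at C2 by acid-induced opening of the benzylic aryl ether at the stage of enol ether 8, and a competing shift of ring B from C2 to C3 that would lead to an isoflavone. The fallback contracts the ring under neutral conditions and sets out from flavanone 7.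
- Deacylative diazo transfer: LiN(SiMe3)2 and CF3CO2CH2CF3 at −78 °C should give (2R)-5,7-bis(benzyloxy)-2-[4-(benzyloxy)phenyl]-3-(trifluoroacetyl)chroman-4-one F8.
- MsN3/Et3N in MeCN should then give (2S)-5,7-bis(benzyloxy)-2-[4-(benzyloxy)phenyl]-3-diazochroman-4-one F9.
- Photochemical Wolff rearrangement in MeOH (C4a shifts from C4 to C3, and the ketene is trapped by MeOH), followed by equilibration with DBU to the trans ester, comes back to the route at 9.

Step 9. What may go wrong: self-condensation of electrophile 3 through its own free C8 and chain growth of 15 at the free C8 of its upper unit while the hindered dimer 14 reacts slowly, together with attack at a C6 position. The fallback caps C8 of the upper unit and sets out from 2.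
- NBS in CH2Cl2 at −20 °C should give (2R,3R)-5,7-bis(benzyloxy)-2-[4-(benzyloxy)phenyl]-8-bromochroman-3-ol F10.
- DDQ/2-ethoxyethanol should give (2R,3R,4S)-5,7-bis(benzyloxy)-2-[4-(benzyloxy)phenyl]-8-bromo-4-(2-ethoxyethoxy)chroman-3-ol F11.
- Me3SiOTf coupling with 14, now possible in equimolar amounts, should give the 8-bromo derivative of 15, F12.
- Hydrogenolysis over Pd(OH)2/C with Et3N removes bromine and benzyl groups together and comes back to the route at 16.

**Further compounds**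

F1 | step 8 | (2R,4R)-5,7-bis(benzyloxy)-2-[4-(benzyloxy)phenyl]chroman-4-ol (2,4-cis) | O[C@@H]1C[C@H](c2ccc(OCc3ccccc3)cc2)Oc2cc(OCc3ccccc3)cc(OCc3ccccc3)c12
F2 | step 8 | (2R)-5,7-bis(benzyloxy)-2-[4-(benzyloxy)phenyl]-2H-chromene | C1=C[C@H](c2ccc(OCc3ccccc3)cc2)Oc2cc(OCc3ccccc3)cc(OCc3ccccc3)c12
F3 | step 8 | 5,7,4'-tri-O-benzyl-ent-afzelechin, (2S,3R)-5,7-bis(benzyloxy)-2-[4-(benzyloxy)phenyl]chroman-3-ol | O[C@@H]1Cc2c(OCc3ccccc3)cc(OCc3ccccc3)cc2O[C@H]1c1ccc(OCc2ccccc2)cc1
F4 | step 8 | (2S)-5,7-bis(benzyloxy)-2-[4-(benzyloxy)phenyl]chroman-3-one | O=C1Cc2c(OCc3ccccc3)cc(OCc3ccccc3)cc2O[C@H]1c1ccc(OCc2ccccc2)cc1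
F5 | step 8 | 5,7,4'-tri-O-benzyl-ent-epiafzelechin, (2S,3S)-5,7-bis(benzyloxy)-2-[4-(benzyloxy)phenyl]chroman-3-ol | O[C@H]1Cc2c(OCc3ccccc3)cc(OCc3ccccc3)cc2O[C@H]1c1ccc(OCc2ccccc2)cc1
F6 | step 8 | 3,5,7,4'-tetra-O-benzyl-ent-epiafzelechin, (2S,3S)-3,5,7-tris(benzyloxy)-2-[4-(benzyloxy)phenyl]chromane | c1ccccc1CO[C@H]1Cc2c(OCc3ccccc3)cc(OCc3ccccc3)cc2O[C@H]1c1ccc(OCc2ccccc2)cc1
F7 | step 8 | (2S,3S,4R)-3,5,7-tris(benzyloxy)-2-[4-(benzyloxy)phenyl]-4-(2-ethoxyethoxy)chromane (4α ether) | c1ccccc1CO[C@H]1[C@H](OCCOCC)c2c(OCc3ccccc3)cc(OCc3ccccc3)cc2O[C@H]1c1ccc(OCc2ccccc2)cc1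
F8 | step 5 | (2R)-5,7-bis(benzyloxy)-2-[4-(benzyloxy)phenyl]-3-(trifluoroacetyl)chroman-4-one (2,3-trans, keto form) | O=C1[C@@H](C(=O)C(F)(F)F)[C@H](c2ccc(OCc3ccccc3)cc2)Oc2cc(OCc3ccccc3)cc(OCc3ccccc3)c12
F9 | step 5 | (2S)-5,7-bis(benzyloxy)-2-[4-(benzyloxy)phenyl]-3-diazochroman-4-one | O=C1C(=[N+]=[N-])[C@H](c2ccc(OCc3ccccc3)cc2)Oc2cc(OCc3ccccc3)cc(OCc3ccccc3)c12
F10 | step 9 | (2R,3R)-5,7-bis(benzyloxy)-2-[4-(benzyloxy)phenyl]-8-bromochroman-3-ol | O[C@@H]1Cc2c(OCc3ccccc3)cc(OCc3ccccc3)c(Br)c2O[C@@H]1c1ccc(OCc2ccccc2)cc1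
F11 | step 9 | (2R,3R,4S)-5,7-bis(benzyloxy)-2-[4-(benzyloxy)phenyl]-8-bromo-4-(2-ethoxyethoxy)chroman-3-ol | O[C@@H]1[C@@H](OCCOCC)c2c(OCc3ccccc3)cc(OCc3ccccc3)c(Br)c2O[C@@H]1c1ccc(OCc2ccccc2)cc1
F12 | step 9 | 8-bromo-5,7,4'-tri-O-benzyl-epiafzelechin-(4β→8)-3,5,7,4'-tetra-O-benzyl-ent-epiafzelechin-(4α→8)-5,7,4'-tri-O-benzyl-epiafzelechin | c9ccccc9COc1ccc([C@H]2Oc3c(Br)c(OCc9ccccc9)cc(OCc9ccccc9)c3[C@H](c3c(OCc9ccccc9)cc(OCc9ccccc9)c4c3O[C@@H](c3ccc(OCc9ccccc9)cc3)[C@@H](OCc3ccccc3)[C@@H]4c3c(OCc9ccccc9)cc(OCc9ccccc9)c4c3O[C@H](c3ccc(OCc9ccccc9)cc3)[C@H](O)C4)[C@H]2O)cc1
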